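The rate constants were set for the occasion; no experiment stands behind them.

The meeting began with a leftover: with 0.900 equiv of coupling partner, the limiting reagent, substrate is left over on paper, so the question was how much target the catalyst delivers within the run.

    substrate + free catalyst ⇌ catalyst intermediate A (K1 = 68 L mol⁻¹, k1 = 4120 L mol⁻¹ min⁻¹)
    coupling partner + catalyst intermediate A ⇌ catalyst intermediate B (K2 = 31.3 L mol⁻¹, k2 = 2490 L mol⁻¹ min⁻¹)
    catalyst intermediate B → released group + catalyst intermediate C (k3 = 210 min⁻¹)
    catalyst intermediate C → free catalyst + target (k4 = 175 min⁻¹)
    substrate + target → side product (k5 = 0.804 L mol⁻¹ min⁻¹)
    free catalyst + released group ⇌ idle complex (K6 = 7.6 L mol⁻¹, k6 = 2.17 L mol⁻¹ min⁻¹)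

| flask | substrate | coupling partner | free catalyst | time | remark |
|---|---|---|---|---|---|
| maple | 0.050 M | 0.900 equiv (fed, over 20.0 min) | 0.055 mol% | 25 min | a stirred flask in which coupling partner is dosed at a steady rate over 20.0 min without added volume, worked up at 25 min |
| oak | 0.050 M | 0.900 equiv | 0.055 mol% |  | one stirred flow tank at steady state, fed with the mixture as stated, mean residence time 25 min |
| birch | 0.050 M (fed, over 20.0 min) | 0.900 equiv | 0.055 mol% | 25 min | all but substrate at the start; substrate goes in evenly over 20.0 min, the run ends at 25 min |
| ash | 0.050 M | 0.900 equiv | 0.055 mol% | 25 min | a closed flask charged with all of it at once and left for 25 min |

- percent here means substrate units held: one side product counts as two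
- what is said of released group includes idle complex
- the stated concentrations are those of everything mixed, before any reaction; amounts are the same in each set-up
- the feed brings no volume worth counting
- run time (maple): 25 min

- the set-up with the highest amount of target at the outlet or at the end, in percent of the substrate put in ("none" if the first two lie within 2 percentage points) (maple / oak / birch / ash / none)
- amount of target at the outlet or at the end, in percent of the substrate put in, maple
- amount of target at the outlet or at the end, in percent of the substrate put in, oak
- amount of target at the outlet or at the end, in percent of the substrate put in, birch
- amount of target at the outlet or at the end, in percent of the substrate put in, ash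

I argued that we should count turnovers, not integrate. One turnover is a chain of waits: free catalyst catches substrate, catalyst intermediate A catches coupling partner, some of each falls back, and intermediates B and C then pass on. At the start of ash, before any released group exists to form idle complex, these waits add up to 0.0313 min.

The partner's charge asks for 1640 turnovers, and 25 min allows 800 at that pace, about half of them. I proposed carrying one figure, the turnover budget, meaning the loading times the run time divided by the turnover time, or the fraction of the charge passed at the opening pace. For ash it is 44.0%, a figure reckoned at the opening fractions.

I added that target is also consumed. At the charged substrate level its half-life by that step alone is 17.2 min, shorter than the run. Maple opens without partner and birch without substrate; I put ash first and gave no further figures.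

The forecast's author, working by hand, then reported 18.8% for maple, called “starved of partner early”, with 18.1% for oak, 21.4% for birch and 24.4% for ash, so ash came first.

The simulation gives 18.8% for maple, 18.1% for oak, 21.4% for birch and 24.5% for ash, so ash stands first. With the substrate and target step struck out, ash holds 35.6% target, or 80.9% of its budget. In oak, substrate reads 60.0% of the charge beside 18.1% target, so 29.1% has been turned and partner stands at 60.9%. At those fractions, with idle complex uncounted, one oak turnover takes 0.0457 min, which brings the budget to 30.1%.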